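The plan disconnects the C5–C10 ring-fusion bond (labdane numbering) together with C3–C4 by an intramolecular Diels–Alder reaction, so that rings A and B of the trans-decalin arise in one operation from an acyclic trienoate. The precursor carries a tiglate-type dienophile (C4=C5), a C6–C9 tether with a silyloxy stereocentre at C6 and a ketone at C8, and a 1,1-disubstituted diene (C10=C1–C2=C3). The step exploits the contiguous C4 (quaternary)–C5–C10 (quaternary) array: alkene geometry encodes C4, the C6 centre directs both faces, and the C8 ketone later allows C9 equilibration and installation of the exocyclic methylene.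

Key step: step 7

Remark on numbering: positions are given in the labdane numbering of the target (ring A = C-1 to C-5 and C-10; ring B = C-5 to C-10; C-11 to C-15 side chain with C-16 methyl on C-13; C-17 exocyclic methylene carbon; C-18 methyl and C-19 carboxyl carbon on C-4; C-20 methyl on C-10).

Assumption: the C-9 centre, which is α to the C-8 ketone, is carried as an epimeric mixture from step 4 to step 7 and is set under thermodynamic control in step 8.

Step 1
Reactants: 1 2,2-dimethoxyacetaldehyde; 2 methyl 2-(triphenylphosphoranylidene)propanoate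
Product: 3 methyl (2E)-4,4-dimethoxy-2-methylbut-2-enoate
Conditions: CH2Cl2, rt
Reagents that add atoms: none
Why: Wittig olefination of an unhindered aldehyde with an α-methyl ester-stabilised ylide is reliably E-selective, which fixes the tiglate geometry (ester trans to the future C-6) on which the C-4 to C-5 relationship of the key step depends.

Step 2
Reactants: 3 methyl (2E)-4,4-dimethoxy-2-methylbut-2-enoate
Product: 4 methyl (2E)-2-methyl-4-oxobut-2-enoate
Conditions: 1 M aq. HCl, acetone, rt
Reagents that add atoms: water, O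
Why: Acid-catalysed acetal hydrolysis should unmask the aldehyde without touching the conjugated ester, and the E alkene is the thermodynamically preferred isomer so it should be retained.

Step 3
Reactants: 5 (3E)-4-methoxypent-3-en-2-one; 6 allylmagnesium bromide
Product: 8 4-methylhepta-3,6-dien-2-one (E/Z mixture), via dienyl carbinol 7 (not isolated)
Conditions: THF, −78 → 0 °C; then 2 M aq. HCl, rt
Reagents that add atoms: water, O
Why: Grignard 1,2-addition to a vinylogous ester followed by acid-promoted enol ether hydrolysis and dehydration (Stork–Danheiser-type carbonyl transposition) should give the β,β-disubstituted enone, whose double-bond geometry is irrelevant because it is erased in step 4.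

Step 4
Reactants: 8 4-methylhepta-3,6-dien-2-one; 9 benzyl 2-iodoethyl ether
Product: 10 (4E)-3-[2-(benzyloxy)ethyl]-4-methylhepta-4,6-dien-2-one (racemic)
Conditions: KOtBu, THF, −78 → −40 °C; then 9, DMPU, −40 °C → rt
Reagents that add atoms: none
Why: Deprotonation at the doubly allylic γ-position gives an extended trienolate whose kinetically preferred α-alkylation (deconjugative alkylation of an extended enolate) installs the C-11/C-12 arm and the conjugated diene at once, the extended enolate geometry being expected to give the E trisubstituted alkene, while the new C-9 centre is formed as a racemate and corrected later.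

Step 5
Reactants: 10 (4E)-3-[2-(benzyloxy)ethyl]-4-methylhepta-4,6-dien-2-one; 4 methyl (2E)-2-methyl-4-oxobut-2-enoate
Product: 11 methyl (2E,4R,8E)-7-[2-(benzyloxy)ethyl]-4-hydroxy-2,8-dimethyl-6-oxoundeca-2,8,10-trienoate (C-7 epimers)
Conditions: (−)-Ipc2BCl, Et3N, Et2O, 0 °C; then 4, −78 → −20 °C; then MeOH, pH 7 buffer, H2O2, 0 °C
Reagents that add atoms: none
Why: Paterson boron aldol reaction, in which the bulky chloroborane enolises the methyl side of the α′-branched ketone and the isopinocampheyl ligands are expected to direct the enolate to the Re face of the non-enolisable enal to give the R carbinol (C-6), this antipode of the reagent being exchanged for (+)-Ipc2BCl if the sense of induction proved opposite.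

Step 6
Reactants: 11 methyl (2E,4R,8E)-7-[2-(benzyloxy)ethyl]-4-hydroxy-2,8-dimethyl-6-oxoundeca-2,8,10-trienoate
Product: 12 methyl (2E,4R,8E)-7-[2-(benzyloxy)ethyl]-4-[(tert-butyldimethylsilyl)oxy]-2,8-dimethyl-6-oxoundeca-2,8,10-trienoate (C-7 epimers)
Conditions: TBSOTf, 2,6-lutidine, CH2Cl2, −78 °C
Reagents that add atoms: tert-butyldimethylsilyl trifluoromethanesulfonate (TBSOTf), CC(C)(C)[Si](C)(C)OS(=O)(=O)C(F)(F)F
Why: Low-temperature silylation with a silyl triflate and a hindered base protects the β-hydroxy ketone without retro-aldol cleavage or dehydration and provides the bulky allylic substituent that steers the key step.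

Step 7
Reactants: 12 methyl (2E,4R,8E)-7-[2-(benzyloxy)ethyl]-4-[(tert-butyldimethylsilyl)oxy]-2,8-dimethyl-6-oxoundeca-2,8,10-trienoate
Product: 13 methyl (1S,4aR,5RS,8R,8aS)-5-[2-(benzyloxy)ethyl]-8-[(tert-butyldimethylsilyl)oxy]-1,4a-dimethyl-6-oxo-1,2,4a,5,6,7,8,8a-octahydronaphthalene-1-carboxylate (C-9 epimers in labdane numbering)
Conditions: BHT (cat.), toluene (0.01 M), 175 °C, sealed tube
Reagents that add atoms: none
Why: Thermal intramolecular Diels–Alder reaction in which the E-configured 2-methyl enoate (C-4=C-5) adds suprafacially to the diene (C-10=C-1–C-2=C-3) in a concerted but asynchronous [4+2] process that forms C-5–C-10 together with C-3–C-4. The closest known reaction type is the cyclisation of 2,8,10-undecatrienoates to trans-fused octalins, which also tolerates α-methyl dienophiles that generate a quaternary carbon next to the ring fusion. Ring A is closed by the cycloaddition itself as the new cyclohexene, and ring B is closed by the C-5–C-10 bond alone, with the C-6 to C-9 chain as a four-atom tether held in a chair-like arrangement. C-4 is set relative to C-5 by the E geometry of the dienophile (methyl cis to C-6), C-5 relative to C-6 by allylic 1,3-strain that keeps H-6 eclipsed with the C-4 methyl and puts the silyloxy group outside and anti to the forming bond, and C-10 relative to C-5 by the E diene geometry combined with the ester-endo transition state, which gives the trans ring fusion. The step needs endo over exo selectivity and a cycloaddition that outruns hydrogen shift in the Z-methyl diene, for which the conformational lock at C-6, high dilution and a radical inhibitor are relied on; C-9 is not controlled here and is corrected in step 8.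

Step 8
Reactants: 13 methyl (1S,4aR,5RS,8R,8aS)-5-[2-(benzyloxy)ethyl]-8-[(tert-butyldimethylsilyl)oxy]-1,4a-dimethyl-6-oxo-1,2,4a,5,6,7,8,8a-octahydronaphthalene-1-carboxylate
Product: 15 methyl (1S,4aR,5S,8R,8aS)-8-[(tert-butyldimethylsilyl)oxy]-5-(2-hydroxyethyl)-1,4a-dimethyl-6-oxodecahydronaphthalene-1-carboxylate, via hydroxy ketone epimers 14 (not isolated)
Conditions: H2 (1 atm), Pd/C (10 wt%), EtOAc, rt; filter; then K2CO3, MeOH, rt
Reagents that add atoms: none
Why: Heterogeneous hydrogenation saturates the only alkene (C-1=C-2) and hydrogenolyses the benzyl ether, and mild base then equilibrates the enolisable C-9 centre to the more stable equatorial side chain (the arrangement found in 8-oxo labdanes), setting C-9 under thermodynamic control.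

Step 9
Reactants: 15 methyl (1S,4aR,5S,8R,8aS)-8-[(tert-butyldimethylsilyl)oxy]-5-(2-hydroxyethyl)-1,4a-dimethyl-6-oxodecahydronaphthalene-1-carboxylate; 16 2-(triphenylphosphoranylidene)propanal
Product: 18 methyl (1S,4aR,5S,8R,8aS)-8-[(tert-butyldimethylsilyl)oxy]-1,4a-dimethyl-5-[(2E)-3-methyl-4-oxobut-2-en-1-yl]-6-oxodecahydronaphthalene-1-carboxylate, via keto aldehyde 17 (not isolated)
Conditions: Dess–Martin periodinane, CH2Cl2, 0 °C → rt; then 16, rt → 40 °C
Reagents that add atoms: none
Why: Dess–Martin oxidation of the primary alcohol followed in the same flask by Wittig olefination with a formyl-stabilised ylide, which reacts with the aldehyde but not with the hindered ketone and is weakly basic, should give the E trisubstituted enal (C-12=C-13).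

Step 10
Reactants: 18 methyl (1S,4aR,5S,8R,8aS)-8-[(tert-butyldimethylsilyl)oxy]-1,4a-dimethyl-5-[(2E)-3-methyl-4-oxobut-2-en-1-yl]-6-oxodecahydronaphthalene-1-carboxylate
Product: 19 methyl (1S,4aS,5R,8R,8aS)-8-[(tert-butyldimethylsilyl)oxy]-1,4a-dimethyl-6-methylidene-5-[(2E)-3-methylpenta-2,4-dien-1-yl]decahydronaphthalene-1-carboxylate
Conditions: Zn, CH2Br2, TiCl4, THF/CH2Cl2, 0 °C → rt
Reagents that add atoms: dibromomethane, BrCBr
Why: Lombardo methylenation is non-basic, so it should convert both the hindered C-8 ketone and the enal aldehyde into methylene groups in one operation without epimerisation at C-9, β-elimination of the silyloxy group or attack on the ester.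

Step 11
Reactants: 19 methyl (1S,4aS,5R,8R,8aS)-8-[(tert-butyldimethylsilyl)oxy]-1,4a-dimethyl-6-methylidene-5-[(2E)-3-methylpenta-2,4-dien-1-yl]decahydronaphthalene-1-carboxylate
Product: 20 (1S,4aS,5R,8R,8aS)-8-[(tert-butyldimethylsilyl)oxy]-1,4a-dimethyl-6-methylidene-5-[(2E)-3-methylpenta-2,4-dien-1-yl]decahydronaphthalene-1-carboxylic acid
Conditions: NaSEt, DMF, 100 °C; then 1 M aq. HCl
Reagents that add atoms: none
Why: SN2 demethylation by thiolate at the ester methyl group cleaves the hindered tertiary ester, which resists saponification, and should leave the silyl ether, the exocyclic alkene and the diene untouched.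

Step 12
Reactants: 20 (1S,4aS,5R,8R,8aS)-8-[(tert-butyldimethylsilyl)oxy]-1,4a-dimethyl-6-methylidene-5-[(2E)-3-methylpenta-2,4-dien-1-yl]decahydronaphthalene-1-carboxylic acid
Product: 21 (1S,4aS,5R,8R,8aS)-8-hydroxy-1,4a-dimethyl-6-methylidene-5-[(2E)-3-methylpenta-2,4-dien-1-yl]decahydronaphthalene-1-carboxylic acid
Conditions: HF·pyridine, pyridine, THF, 0 °C → rt
Reagents that add atoms: none
Why: Buffered fluoride-mediated desilylation frees the C-6 alcohol without acid-induced isomerisation of the exocyclic alkene or the diene.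

Step 13
Reactants: 21 (1S,4aS,5R,8R,8aS)-8-hydroxy-1,4a-dimethyl-6-methylidene-5-[(2E)-3-methylpenta-2,4-dien-1-yl]decahydronaphthalene-1-carboxylic acid
Product: 22 (1S,4aS,5R,8R,8aS)-8-(acetyloxy)-1,4a-dimethyl-6-methylidene-5-[(2E)-3-methylpenta-2,4-dien-1-yl]decahydronaphthalene-1-carboxylic acid (target)
Conditions: Ac2O, DMAP (cat.), pyridine, CH2Cl2, rt; then H2O, THF
Reagents that add atoms: acetic anhydride, CC(=O)OC(C)=O
Why: DMAP-catalysed acetylation of the equatorial secondary alcohol, with hydrolysis of the transient mixed anhydride at the acid during aqueous work-up, should give the acetoxy acid, closure to the strained trans-fused γ-lactone not being expected to compete.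

Compound list
1 | 2,2-dimethoxyacetaldehyde | COC(OC)C=O | starting material
2 | methyl 2-(triphenylphosphoranylidene)propanoate | COC(=O)C(C)=P(c1ccccc1)(c1ccccc1)c1ccccc1 | starting material
3 | methyl (2E)-4,4-dimethoxy-2-methylbut-2-enoate | COC(=O)/C(C)=C/C(OC)OC | intermediate
4 | methyl (2E)-2-methyl-4-oxobut-2-enoate | COC(=O)/C(C)=C/C=O | intermediate
5 | (3E)-4-methoxypent-3-en-2-one | CO/C(C)=C/C(C)=O | starting material
6 | allylmagnesium bromide | C=CC[Mg]Br | starting material
7 | (2E)-2-methoxy-4-methylhepta-2,6-dien-4-ol (racemic) | CO/C(C)=C/C(C)(O)CC=C | intermediate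
8 | 4-methylhepta-3,6-dien-2-one (E/Z mixture) | CC(=O)C=C(C)CC=C | intermediate
9 | benzyl 2-iodoethyl ether | ICCOCc1ccccc1 | starting material
10 | (4E)-3-[2-(benzyloxy)ethyl]-4-methylhepta-4,6-dien-2-one (racemic) | CC(=O)C(CCOCc1ccccc1)/C(C)=C/C=C | intermediate
11 | methyl (2E,4R,8E)-7-[2-(benzyloxy)ethyl]-4-hydroxy-2,8-dimethyl-6-oxoundeca-2,8,10-trienoate (C-7 epimers) | COC(=O)/C(C)=C/[C@H](O)CC(=O)C(CCOCc1ccccc1)/C(C)=C/C=C | intermediate
12 | methyl (2E,4R,8E)-7-[2-(benzyloxy)ethyl]-4-[(tert-butyldimethylsilyl)oxy]-2,8-dimethyl-6-oxoundeca-2,8,10-trienoate (C-7 epimers) | COC(=O)/C(C)=C/[C@H](O[Si](C)(C)C(C)(C)C)CC(=O)C(CCOCc1ccccc1)/C(C)=C/C=C | intermediate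
13 | methyl (1S,4aR,5RS,8R,8aS)-5-[2-(benzyloxy)ethyl]-8-[(tert-butyldimethylsilyl)oxy]-1,4a-dimethyl-6-oxo-1,2,4a,5,6,7,8,8a-octahydronaphthalene-1-carboxylate | c3ccccc3COCCC1C(=O)C[C@@H](O[Si](C)(C)C(C)(C)C)[C@H]2[C@@]1(C)C=CC[C@]2(C)C(=O)OC | intermediate
14 | methyl (1S,4aR,5RS,8R,8aS)-8-[(tert-butyldimethylsilyl)oxy]-5-(2-hydroxyethyl)-1,4a-dimethyl-6-oxodecahydronaphthalene-1-carboxylate | OCCC1C(=O)C[C@@H](O[Si](C)(C)C(C)(C)C)[C@H]2[C@@]1(C)CCC[C@]2(C)C(=O)OC | intermediate
15 | methyl (1S,4aR,5S,8R,8aS)-8-[(tert-butyldimethylsilyl)oxy]-5-(2-hydroxyethyl)-1,4a-dimethyl-6-oxodecahydronaphthalene-1-carboxylate | OCC[C@@H]1C(=O)C[C@@H](O[Si](C)(C)C(C)(C)C)[C@H]2[C@@]1(C)CCC[C@]2(C)C(=O)OC | intermediate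
16 | 2-(triphenylphosphoranylidene)propanal | CC(C=O)=P(c1ccccc1)(c1ccccc1)c1ccccc1 | starting material
17 | methyl (1S,4aR,5S,8R,8aS)-8-[(tert-butyldimethylsilyl)oxy]-1,4a-dimethyl-6-oxo-5-(2-oxoethyl)decahydronaphthalene-1-carboxylate | O=CC[C@@H]1C(=O)C[C@@H](O[Si](C)(C)C(C)(C)C)[C@H]2[C@@]1(C)CCC[C@]2(C)C(=O)OC | intermediate
18 | methyl (1S,4aR,5S,8R,8aS)-8-[(tert-butyldimethylsilyl)oxy]-1,4a-dimethyl-5-[(2E)-3-methyl-4-oxobut-2-en-1-yl]-6-oxodecahydronaphthalene-1-carboxylate | O=C/C(C)=C/C[C@@H]1C(=O)C[C@@H](O[Si](C)(C)C(C)(C)C)[C@H]2[C@@]1(C)CCC[C@]2(C)C(=O)OC | intermediate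
19 | methyl (1S,4aS,5R,8R,8aS)-8-[(tert-butyldimethylsilyl)oxy]-1,4a-dimethyl-6-methylidene-5-[(2E)-3-methylpenta-2,4-dien-1-yl]decahydronaphthalene-1-carboxylate | C=C/C(C)=C/C[C@@H]1C(=C)C[C@@H](O[Si](C)(C)C(C)(C)C)[C@H]2[C@@]1(C)CCC[C@]2(C)C(=O)OC | intermediate
20 | (1S,4aS,5R,8R,8aS)-8-[(tert-butyldimethylsilyl)oxy]-1,4a-dimethyl-6-methylidene-5-[(2E)-3-methylpenta-2,4-dien-1-yl]decahydronaphthalene-1-carboxylic acid | C=C/C(C)=C/C[C@@H]1C(=C)C[C@@H](O[Si](C)(C)C(C)(C)C)[C@H]2[C@@]1(C)CCC[C@]2(C)C(=O)O | intermediate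
21 | (1S,4aS,5R,8R,8aS)-8-hydroxy-1,4a-dimethyl-6-methylidene-5-[(2E)-3-methylpenta-2,4-dien-1-yl]decahydronaphthalene-1-carboxylic acid | C=C/C(C)=C/C[C@@H]1C(=C)C[C@@H](O)[C@H]2[C@@]1(C)CCC[C@]2(C)C(=O)O | intermediate
22 | (1S,4aS,5R,8R,8aS)-8-(acetyloxy)-1,4a-dimethyl-6-methylidene-5-[(2E)-3-methylpenta-2,4-dien-1-yl]decahydronaphthalene-1-carboxylic acid; labdane numbering 4S,5S,6R,9R,10S | C=C/C(C)=C/C[C@@H]1C(=C)C[C@@H](OC(C)=O)[C@H]2[C@@]1(C)CCC[C@]2(C)C(=O)O | target

Total step count: 13. Longest linear sequence: 11 steps (5 → 8 → 10 → 11 → 12 → 13 → 15 → 18 → 19 → 20 → 21 → 22); the enal 4 is made in a 2-step side branch.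

Steps most likely to fail

Step 7 (key cycloaddition). The cycloaddition at the hindered diene terminus may be slower than hydrogen shift in the Z-methyl diene or thermal loss of the silyloxy group, and exo (cis-fused) closure may compete with the endo mode. The fallback sets out from 10 and comes back at 13; it activates the dienophile as an aldehyde and closes the rings with a Lewis acid at low temperature instead of by heat. Ketone 10 is added in the same boron aldol reaction to the known (2E)-4,4-dimethoxy-3-methylbut-2-enal F1 to give the hydroxy ketone acetal F2, which is silylated (TBSOTf, 2,6-lutidine) to the silyl ether acetal F3. Oxalic acid on wet silica releases the trienal F4, and Me2AlCl (CH2Cl2, −78 → −20 °C) should close it through the same endo transition state to the octalin aldehyde F5. Pinnick oxidation (NaClO2, NaH2PO4, 2-methylbut-2-ene) gives the acid F6, and Me3SiCHN2 in MeOH/toluene returns the methyl ester 13.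

Step 4 (trienolate alkylation). Alkylation may occur at the γ- or ε-carbon or at oxygen, a second alkylation at C-9 may follow, and the E geometry of the new trisubstituted alkene may be eroded. The fallback sets out from 9 and comes back at 10; it builds the diene stereospecifically by alkyne carbometalation. Ethyl acetoacetate F7 is C-alkylated with 9 (NaH, THF/DMF) to the keto ester F8, and the ketone is protected as the dioxolane ester F9 (ethylene glycol, TsOH, benzene, reflux). DIBAL-H at −78 °C gives the aldehyde F10, and Ohira–Bestmann homologation (dimethyl (1-diazo-2-oxopropyl)phosphonate, K2CO3, MeOH) gives the alkyne F11. Negishi carboalumination (Me3Al, Cp2ZrCl2) followed by coupling of the alkenylalane with vinyl bromide (Pd(PPh3)4, ZnCl2) gives the dioxolane diene F12 with syn-defined E geometry, and PPTS in wet acetone releases ketone 10.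

Step 5 (asymmetric aldol). Enantiofacial control by the boron ligands may be incomplete or of the opposite sense, which would carry through to every later stereocentre. The fallback sets out from 10 and comes back at 11; it replaces the stoichiometric chiral boron enolate by a catalytic enantioselective Mukaiyama aldol addition. Kinetic enolisation of 10 (LDA, THF, −78 °C) and trapping with Me3SiCl gives the silyl enol ether F13. This is added to 4 with SiCl4, a chiral bisphosphoramide catalyst of the antipode that gives Re-face attack, and iPr2NEt in CH2Cl2 at −78 °C, a system suited to conjugated aldehydes; aqueous work-up gives 11 directly.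

Further compounds
F1 | step 7 | (2E)-4,4-dimethoxy-3-methylbut-2-enal | COC(OC)/C(C)=C/C=O
F2 | step 7 | (2E,4R,8E)-7-[2-(benzyloxy)ethyl]-4-hydroxy-1,1-dimethoxy-2,8-dimethylundeca-2,8,10-trien-6-one (C-7 epimers) | COC(OC)/C(C)=C/[C@H](O)CC(=O)C(CCOCc1ccccc1)/C(C)=C/C=C
F3 | step 7 | (2E,4R,8E)-7-[2-(benzyloxy)ethyl]-4-[(tert-butyldimethylsilyl)oxy]-1,1-dimethoxy-2,8-dimethylundeca-2,8,10-trien-6-one (C-7 epimers) | COC(OC)/C(C)=C/[C@H](O[Si](C)(C)C(C)(C)C)CC(=O)C(CCOCc1ccccc1)/C(C)=C/C=C
F4 | step 7 | (2E,4R,8E)-7-[2-(benzyloxy)ethyl]-4-[(tert-butyldimethylsilyl)oxy]-2,8-dimethyl-6-oxoundeca-2,8,10-trienal (C-7 epimers) | O=C/C(C)=C/[C@H](O[Si](C)(C)C(C)(C)C)CC(=O)C(CCOCc1ccccc1)/C(C)=C/C=C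
F5 | step 7 | (1S,4aR,5RS,8R,8aS)-5-[2-(benzyloxy)ethyl]-8-[(tert-butyldimethylsilyl)oxy]-1,4a-dimethyl-6-oxo-1,2,4a,5,6,7,8,8a-octahydronaphthalene-1-carbaldehyde | c3ccccc3COCCC1C(=O)C[C@@H](O[Si](C)(C)C(C)(C)C)[C@H]2[C@@]1(C)C=CC[C@]2(C)C=O
F6 | step 7 | (1S,4aR,5RS,8R,8aS)-5-[2-(benzyloxy)ethyl]-8-[(tert-butyldimethylsilyl)oxy]-1,4a-dimethyl-6-oxo-1,2,4a,5,6,7,8,8a-octahydronaphthalene-1-carboxylic acid | c3ccccc3COCCC1C(=O)C[C@@H](O[Si](C)(C)C(C)(C)C)[C@H]2[C@@]1(C)C=CC[C@]2(C)C(=O)O
F7 | step 4 | ethyl acetoacetate | CCOC(=O)CC(C)=O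
F8 | step 4 | ethyl 2-acetyl-4-(benzyloxy)butanoate | CCOC(=O)C(CCOCc1ccccc1)C(C)=O
F9 | step 4 | ethyl 4-(benzyloxy)-2-(2-methyl-1,3-dioxolan-2-yl)butanoate | CCOC(=O)C(CCOCc1ccccc1)C2(C)OCCO2
F10 | step 4 | 4-(benzyloxy)-2-(2-methyl-1,3-dioxolan-2-yl)butanal | O=CC(CCOCc1ccccc1)C2(C)OCCO2
F11 | step 4 | 2-[5-(benzyloxy)pent-1-yn-3-yl]-2-methyl-1,3-dioxolane | C#CC(CCOCc1ccccc1)C2(C)OCCO2
F12 | step 4 | 2-[(4E)-1-(benzyloxy)-4-methylhepta-4,6-dien-3-yl]-2-methyl-1,3-dioxolane | CC2(OCCO2)C(CCOCc1ccccc1)/C(C)=C/C=C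
F13 | step 5 | {[(4E)-3-[2-(benzyloxy)ethyl]-4-methylhepta-1,4,6-trien-2-yl]oxy}trimethylsilane | C=C(O[Si](C)(C)C)C(CCOCc1ccccc1)/C(C)=C/C=C
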